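## The problem

Isoflavan numbering is used throughout: ring C is O1, C2, C3, C4; ring A is C4a, C5–C8, C8a; ring B is C1'–C6'.

The target 17 is a (3R)-isoflavan, that is a chroman carrying ring B at C3, and both aromatic rings are resorcinols. Its only stereocentre, C3, lies between two methylene groups, cannot be epimerised and has no neighbouring stereocentre or functional group to relay or correct it, so it must be set once, by a reagent, in a step that forms one of its bonds. Ring A is alkylated at C8, the crowded position between O1 and 7-OH, by a 3-hydroxy-3-methylbutyl chain; ring B carries at C5' (ortho to 4'-OH, para to 2'-OH) a 1,1-dimethylallyl group, a quaternary benzylic carbon that no direct alkylation delivers; and of the three phenols only 4'-OH may direct a substituent, so they must be told apart. Acid closes the tertiary carbinol onto 7-OH (2,2-dimethylchroman) and 4'-OH onto the vinyl group (dihydrobenzofuran), and the terminal vinyl group excludes hydrogenation or hydrogenolysis once it is present, so acidic C4 deoxygenation, H2/Pd and Me, Bn or MOM ethers are largely unusable late in the route. The feature the plan exploits is the C3–C4 edge of ring C: C4 is an unsubstituted methylene benzylic to ring A, and C3 holds ring B through the C3–C1' bond. In the 2H-chromene 8 this edge is a cyclic styrene C3=C4; an aryl–palladium species should add with aryl at C3 and Pd at benzylic C4, and the C4–Pd bond then has neither a syn-β-hydrogen (H3 is anti, C4a is aromatic) nor a β-oxygen (O1 is γ), so it can only be reduced, and one step forms C3–C1', joins the two halves and sets C3. Two further retrons follow from the substitution pattern: 7-OH plus the C8 chain is an opened δ-lactone of a locally C2v-symmetric 2-alkylresorcinol, and 4'-OH plus the C5' tert-prenyl group is the product of an aromatic Claisen rearrangement.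

## Retrosynthesis

17 ⇒ 15. The two C–CH3 bonds of the carbinol and the two acyl C–O bonds (O7–CO of a lactone, O2'–CO of a benzoate) are cut together. A lactone is preferred to a C8-prenyl group that would need hydration, because hydration could not distinguish the prenyl from the vinyl group, and because the lactone masks 7-OH and the chain through every earlier step. The forward reaction asks a methyl nucleophile to add twice to the lactone and to remove the benzoate under a non-acidic work-up; 15 needs no other deprotection.

15 ⇒ 13. The C5'–C(CH3)2 bond is cut by a retro-Claisen step to the 4'-O-prenyl ether 13. This is the only disconnection that delivers the quaternary benzylic carbon and frees 4'-OH in the same event. The forward reaction must choose C5' over C3', which lies between two oxygens.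

13 ⇒ 11 + 12. The O4'–C bond is cut. Phenol 11 has a single free OH because O2' is benzoylated and O7 is in the lactone, so no selectivity is asked. The prenyl group is put on after the palladium step because Pd(0)/formate can ionise allylic aryl ethers.

11 ⇒ 8 + 10 (key). The C3–C1' bond is cut and one hydrogen is removed from C4, giving the achiral chromene 8 and the aryl iodide 10. The neighbouring cuts (O1–C2 or C4–C4a ring closure of a 2,3-diarylpropanol, or a C4 carbonyl that is later removed) each need the stereocentre to be made first in a separate operation on a longer chain. Here two flat fragments of twelve and thirteen carbons give the complete core with C3 set. The forward reaction must deliver aryl to C3 rather than C4, select one face of C3=C4, and end by hydride capture.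

8 ⇒ 7 ⇒ 5 + 6. The C4–C4a bond is cut (6-endo hydroarylation of an aryl propargyl ether), then the O1–C2 bond (O-alkylation). Phenol 5 has only one free ortho position, so the ring can close in one way only.

5 ⇒ 3 ⇒ 1 + 2. Ring A is traced to the dione 3 by dehydrogenation, and 3 to the Michael pair 1 + 2. The two oxygens of the intermediate resorcinol 4 are equivalent, so lactonisation is unambiguous and no regiochemical question arises at C8.

10 ⇒ 9. The C–I bond is cut. In 9 the free OH directs iodine para to itself, which is ortho to the benzoate oxygen, exactly the 1',2',4' pattern of ring B with the two oxygens already differentiated.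

## Roads not taken

Alternative 1: the most obvious plan cuts C4–C4a and inserts C2 later. Friedel–Crafts acylation of 5 with a 2,4-dioxygenated phenylacetic acid and one-carbon insertion would give isoflavone A1, and the forward key step would be Ru-catalysed transfer hydrogenation with dynamic kinetic resolution to the cis-isoflavan-4-ol A2, followed by C4 deoxygenation. The chosen plan is better for three reasons. The acylation runs in hot BF3, where the lactone of 5 is itself an acylating agent and a free dihydroxyphenylacetic acid is itself a nucleophile. Ring B enters with two undifferentiated oxygens, or needs a multi-step homologation of a differentiated aldehyde. An oxygen is placed on C4 only to be removed by acid/silane or hydrogenolysis, which collides with the prenyl ether or the vinyl group. It would also be about three steps longer.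

Alternative 2: cut O1–C2 last and C3–C4 as the stereodefining bond. An auxiliary-controlled enolate alkylation of a B-ring arylacetic acid derivative with an A-ring benzylic halide, reduction and phenol release would give the propanol A3, closed by a Mitsunobu etherification. The chosen plan is better because this route uses a stoichiometric auxiliary and four operations for what step 6 does in one. The hydride reduction would also destroy the lactone mask, so ring A would need benzyl-type protection whose removal clashes with the vinyl group, and both fragments need several steps of preparation.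

Alternative 3: use the same fragments, 8 and commercial 4-iodoresorcinol, in a Heck oxyarylation to the cis-pterocarpan A4 (C3–C1' and C4–O2' bonds), then cleave the benzylic C4–O2' bond reductively. It needs no protecting group on ring B and leaves only 4'-OH free. The chosen plan is better because the C4–O bond must later be broken. Hydrogenolysis removes the vinyl group, acid/silane threatens the prenyl ether or the o-(tert-prenyl)phenol, and opening through a p-quinone methide after unmasking 7-OH invites loss of H3 to an isoflav-3-ene and hence loss of configuration. The enantioselective oxyarylation is no better precedented than the reductive variant, which never makes the C4–O bond.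

Key step: step 6

Remark (assumption): 1, 2, 6, 9 and 12 are taken as commercial; in step 6 the ligand is defined as the enantiomer that gives 3R, since the sense of induction on a 2H-chromene cannot be read from precedent and would be shown by the first run.

Step 1
Reactants: 1 cyclohexane-1,3-dione; 2 methyl acrylate
Product: 3 methyl 3-(2,6-dioxocyclohexyl)propanoate
Conditions: NaOMe (0.1 equiv), MeOH, 60 °C
Reagents that add atoms: none
Why: Michael addition of the doubly stabilised C2 enolate of 1 to 2; base is catalytic and 2 is kept near one equivalent to limit a second addition.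

Step 2
Reactants: 3 methyl 3-(2,6-dioxocyclohexyl)propanoate
Product: 5 5-hydroxychroman-2-one, via methyl 3-(2,6-dihydroxyphenyl)propanoate 4 (not isolated)
Conditions: 10% Pd/C, mesitylene, reflux, N2 sweep
Reagents that add atoms: none
Why: Catalytic dehydrogenative aromatisation of a 2-alkylcyclohexane-1,3-dione to the 2-alkylresorcinol 4 (one H2 is lost, the dione being already an enolised cyclohexenone); at this temperature 4 should close the δ-lactone with loss of methanol, and as its two OH groups are equivalent only 5 can form.

Step 3
Reactants: 5 5-hydroxychroman-2-one; 6 propargyl bromide (3-bromoprop-1-yne)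
Product: 7 5-(prop-2-yn-1-yloxy)chroman-2-one
Conditions: K2CO3, acetone, 50 °C
Reagents that add atoms: none
Why: Williamson ether synthesis at the only free phenol; attack of the phenoxide on its own lactone is degenerate in 5 and changes nothing.

Step 4
Reactants: 7 5-(prop-2-yn-1-yloxy)chroman-2-one
Product: 8 9,10-dihydro-2H,8H-pyrano[2,3-f]chromen-8-one
Conditions: Ph3PAuNTf2 (2 mol %), CH2Cl2, rt
Reagents that add atoms: none
Why: Gold(I)-catalysed 6-endo-dig hydroarylation (cycloisomerisation of an aryl propargyl ether to a 2H-chromene); the other ortho position of the ether oxygen is the ring-fusion carbon, so the new C–C bond can only form at the carbon that becomes C4a.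

Step 5
Reactants: 9 3-hydroxyphenyl benzoate (resorcinol monobenzoate)
Product: 10 5-hydroxy-2-iodophenyl benzoate
Conditions: NIS (1.05 equiv), TsOH·H2O (10 mol %), MeCN, 0 °C to rt
Reagents that add atoms: N-iodosuccinimide, O=C1CCC(=O)N1I
Why: Electrophilic aromatic iodination directed by the free OH, the strongest donor; the para position should be preferred over the hindered site between the two oxygens, and acid-activated NIS is para-selective for phenols, which places iodine ortho to the benzoate oxygen (future O2') and para to the free OH (future O4').

Step 6
Reactants: 8 9,10-dihydro-2H,8H-pyrano[2,3-f]chromen-8-one; 10 5-hydroxy-2-iodophenyl benzoate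
Product: 11 5-hydroxy-2-[(3R)-8-oxo-3,4,9,10-tetrahydro-2H,8H-pyrano[2,3-f]chromen-3-yl]phenyl benzoate
Conditions: Pd2(dba)3 (2.5 mol %), Xyl-SDP(O) (6 mol %, antipode chosen for the 3R configuration), HCO2Na (2 equiv), DMA/t-AmOH 4:1, 65 °C
Reagents that add atoms: none
Why: Proposed new method: enantioselective intermolecular reductive Heck reaction (hydroarylation) of a 2H-chromene, for which the closest known reaction types are the racemic Pd-mediated oxyarylation of 2H-chromenes with o-iodophenols and the asymmetric reductive Heck arylation of strained bicyclic alkenes. Mechanism: oxidative addition of Pd(0)L* into the C–I bond of 10, syn migratory insertion of C3=C4 of 8 with aryl to C3 and Pd to benzylic C4 (η3-benzyl stabilised by ring A), exchange of iodide for formate, decarboxylation and C4–H reductive elimination. No ring is closed; the step joins rings A/C to ring B through the C3–C1' bond. The only new stereocentre, C3, is fixed in the migratory insertion, where the chiral ligand on an iodide-free Pd (hemilabile P=O arm, protic co-solvent) selects one enantiotopic face of the planar chromene; the C4–H bond then forms with retention and C4 is not stereogenic. Regioselectivity (aryl to C3, not C4) is secured by the styrene polarisation of C3=C4 and the benzylic stabilisation of C4–Pd, as in the oxyarylation. Hydride capture is secured by the substrate: H3 ends anti to Pd and C4a is aromatic, so there is no syn-β-hydrogen; O1 is γ to Pd, so β-alkoxide elimination is impossible; and O2' is benzoylated, so it cannot attack C4 to give a pterocarpan. The free 4'-OH is para to iodine and cannot interfere, and neither partner carries another alkene at this stage. The ligand enantiomer is chosen to deliver the 3R product.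

Step 7
Reactants: 11 5-hydroxy-2-[(3R)-8-oxo-3,4,9,10-tetrahydro-2H,8H-pyrano[2,3-f]chromen-3-yl]phenyl benzoate; 12 prenyl bromide (1-bromo-3-methylbut-2-ene)
Product: 13 5-[(3-methylbut-2-en-1-yl)oxy]-2-[(3R)-8-oxo-3,4,9,10-tetrahydro-2H,8H-pyrano[2,3-f]chromen-3-yl]phenyl benzoate
Conditions: K2CO3, acetone, rt
Reagents that add atoms: none
Why: Williamson ether synthesis at the single free phenol (4'-OH); at room temperature the allylic bromide should react much faster than any intermolecular acyl transfer from the 2'-benzoate or the lactone.

Step 8
Reactants: 13 5-[(3-methylbut-2-en-1-yl)oxy]-2-[(3R)-8-oxo-3,4,9,10-tetrahydro-2H,8H-pyrano[2,3-f]chromen-3-yl]phenyl benzoate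
Product: 15 5-hydroxy-4-(2-methylbut-3-en-2-yl)-2-[(3R)-8-oxo-3,4,9,10-tetrahydro-2H,8H-pyrano[2,3-f]chromen-3-yl]phenyl benzoate, via ortho-dienone 14 (not isolated)
Conditions: N,N-diethylaniline, 190 °C (sealed tube)
Reagents that add atoms: none
Why: Aromatic Claisen rearrangement ([3,3]) of the aryl prenyl ether through dienone 14, then tautomerisation; C5' should be preferred because C3' lies between O2' and O4', where a quaternary carbon is badly accommodated, and C3 is remote and untouched. Any thermal acyl scrambling among the phenols is harmless because step 9 cleaves every ester.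

Step 9
Reactants: 15 5-hydroxy-4-(2-methylbut-3-en-2-yl)-2-[(3R)-8-oxo-3,4,9,10-tetrahydro-2H,8H-pyrano[2,3-f]chromen-3-yl]phenyl benzoate
Product: 17 4-[(3R)-7-hydroxy-8-(3-hydroxy-3-methylbutyl)-3,4-dihydro-2H-chromen-3-yl]-6-(2-methylbut-3-en-2-yl)benzene-1,3-diol, via methyl ketone 16 (not isolated)
Conditions: MeMgBr (8 equiv), THF, 0 °C to rt; then sat. aq NH4Cl
Reagents that add atoms: methylmagnesium bromide, C[Mg]Br
Why: Grignard addition: the reagent deprotonates 4'-OH, cleaves the benzoate (to 2-phenylpropan-2-ol) and adds twice to the lactone through ketone 16, so one reagent should release 2'-OH, 7-OH and the tertiary carbinol. The near-neutral work-up avoids acid-induced closure of the carbinol onto O7 or of 4'-OH onto the vinyl group.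

## Compound list

1 | cyclohexane-1,3-dione | O=C1CCCC(=O)C1 | starting material
2 | methyl acrylate | C=CC(=O)OC | starting material
3 | methyl 3-(2,6-dioxocyclohexyl)propanoate | COC(=O)CCC1C(=O)CCCC1=O | intermediate
4 | methyl 3-(2,6-dihydroxyphenyl)propanoate (not isolated) | COC(=O)CCc1c(O)cccc1O | intermediate
5 | 5-hydroxychroman-2-one (5-hydroxy-3,4-dihydrocoumarin) | O=C1CCc2c(O)cccc2O1 | intermediate
6 | propargyl bromide (3-bromoprop-1-yne) | C#CCBr | starting material
7 | 5-(prop-2-yn-1-yloxy)chroman-2-one | O=C1CCc2c(OCC#C)cccc2O1 | intermediate
8 | 9,10-dihydro-2H,8H-pyrano[2,3-f]chromen-8-one (2H-chromene with a δ-lactone O7–CO–CH2–CH2–C8, isoflavan numbering) | O=C1CCc2c(O1)ccc1C=CCOc21 | intermediate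
9 | 3-hydroxyphenyl benzoate (resorcinol monobenzoate) | O=C(Oc1cccc(O)c1)c1ccccc1 | starting material
10 | 5-hydroxy-2-iodophenyl benzoate | O=C(Oc1cc(O)ccc1I)c1ccccc1 | intermediate
11 | 5-hydroxy-2-[(3R)-8-oxo-3,4,9,10-tetrahydro-2H,8H-pyrano[2,3-f]chromen-3-yl]phenyl benzoate ((3R)-isoflavan: 2'-OBz, 4'-OH, 7-O/C8 lactone) | O=C(Oc1cc(O)ccc1[C@@H]1COc2c(ccc3OC(=O)CCc23)C1)c1ccccc1 | intermediate
12 | prenyl bromide (1-bromo-3-methylbut-2-ene) | CC(C)=CCBr | starting material
13 | 5-[(3-methylbut-2-en-1-yl)oxy]-2-[(3R)-8-oxo-3,4,9,10-tetrahydro-2H,8H-pyrano[2,3-f]chromen-3-yl]phenyl benzoate | O=C(Oc1cc(OCC=C(C)C)ccc1[C@@H]1COc2c(ccc3OC(=O)CCc23)C1)c1ccccc1 | intermediate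
14 | ortho-dienone tautomer of 15 (C4'=O; C5' sp3 with H and the 2-methylbut-3-en-2-yl group, both C5' epimers; not isolated) | O=C(OC1=CC(=O)C(C(C)(C)C=C)C=C1[C@@H]1COc2c(ccc3OC(=O)CCc23)C1)c1ccccc1 | intermediate
15 | 5-hydroxy-4-(2-methylbut-3-en-2-yl)-2-[(3R)-8-oxo-3,4,9,10-tetrahydro-2H,8H-pyrano[2,3-f]chromen-3-yl]phenyl benzoate | O=C(Oc1cc(O)c(C(C)(C)C=C)cc1[C@@H]1COc2c(ccc3OC(=O)CCc23)C1)c1ccccc1 | intermediate
16 | 4-{(3R)-3-[2,4-dihydroxy-5-(2-methylbut-3-en-2-yl)phenyl]-7-hydroxy-3,4-dihydro-2H-chromen-8-yl}butan-2-one (not isolated) | C=CC(C)(C)c1cc([C@@H]2COc3c(ccc(O)c3CCC(C)=O)C2)c(O)cc1O | intermediate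
17 | 4-[(3R)-7-hydroxy-8-(3-hydroxy-3-methylbutyl)-3,4-dihydro-2H-chromen-3-yl]-6-(2-methylbut-3-en-2-yl)benzene-1,3-diol | C=CC(C)(C)c1cc([C@@H]2COc3c(ccc(O)c3CCC(C)(C)O)C2)c(O)cc1O | target

## Step count and least certain steps

Total step count: 9. Longest linear sequence: 8 steps (steps 1, 2, 3, 4, 6, 7, 8, 9 from 1); the ring-B branch is step 5.

Step 6 (key step, proposed new method). Most likely failure is poor facial selectivity in the migratory insertion if iodide stays on palladium and a phosphine arm dissociates instead. Also possible are reduction of the aryl iodide by formate before insertion, and erosion of configuration by epimerisation of the C4–Pd intermediate followed by β-hydride elimination and re-addition. The fallback uses known chemistry, sets out from 8 and 10 and returns at 11. Bromohydrin formation on 8 (NBS, aqueous THF) would give (±)-trans-3-bromo-4-hydroxy-3,4,9,10-tetrahydro-2H,8H-pyrano[2,3-f]chromen-8-one F1, and acid-catalysed dehydration (TsOH, toluene, reflux) the 3-bromo-2H-chromene F2. Miyaura borylation of 10 (B2pin2, PdCl2(dppf), KOAc) would give the pinacol boronate F3, and Suzuki–Miyaura coupling of F2 with F3 (K3PO4) the isoflav-3-ene F4. Iridium-catalysed asymmetric hydrogenation of F4 with a chiral P,N-ligand complex, the established entry to chiral isoflavans from 3-aryl-2H-chromenes, would then give 11; no other alkene is present at that stage.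

Step 8. Most likely failure is migration to C3', further ("abnormal") rearrangement of the o-(1,1-dimethylallyl)phenol at 190 °C, or thermal loss of the prenyl group. The fallback replaces the sigmatropic step by cross-coupling, sets out from 11 and returns at 15. Ortho-iodination of 11 (NIS; C5' is the open position ortho to 4'-OH) would give 5-hydroxy-4-iodo-2-[(3R)-8-oxo-3,4,9,10-tetrahydro-2H,8H-pyrano[2,3-f]chromen-3-yl]phenyl benzoate F5, and a ligand-controlled γ-selective Suzuki–Miyaura coupling of F5 with prenylboronic acid pinacol ester (K3PO4) would give 15.

Step 9. Most likely failure is stalling at the ketone stage through enolisation of 16 by the Grignard reagent or precipitation of the polyanionic magnesium salts. The fallback separates acyl cleavage from carbinol formation, sets out from 15 and returns at 17. Aminolysis with MeNH(OMe)·HCl/i-PrMgCl would open the lactone to the N-methoxy-N-methylamide F6 and remove the benzoate as N-methoxy-N-methylbenzamide; MeMgBr would convert F6 into ketone 16, now isolated, and MeLi/CeCl3 would add to 16 to give 17.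

Step 4. Most likely failure is slow cyclisation because the acyloxy group deactivates the arene, with alkyne hydration or oligomerisation of the chromene on the Lewis-acidic catalyst taking over. The fallback builds the chromene from a carbonyl group, sets out from 5 and returns at 8. Ortho-formylation of 5 (MgCl2, Et3N, paraformaldehyde) would give 5-hydroxy-2-oxochromane-6-carbaldehyde F7, and reaction of F7 with vinyltriphenylphosphonium bromide and K2CO3 (oxa-Michael addition, then intramolecular Wittig reaction) would give 8.

## Further compounds

F1 | step 6 | (±)-trans-3-bromo-4-hydroxy-3,4,9,10-tetrahydro-2H,8H-pyrano[2,3-f]chromen-8-one (racemic) | O=C1CCc2c(O1)ccc1C(O)C(Br)COc21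
F2 | step 6 | 3-bromo-9,10-dihydro-2H,8H-pyrano[2,3-f]chromen-8-one | O=C1CCc2c(O1)ccc1C=C(Br)COc21
F3 | step 6 | 5-hydroxy-2-(4,4,5,5-tetramethyl-1,3,2-dioxaborolan-2-yl)phenyl benzoate | O=C(Oc1cc(O)ccc1B1OC(C)(C)C(C)(C)O1)c1ccccc1
F4 | step 6 | 5-hydroxy-2-(8-oxo-9,10-dihydro-2H,8H-pyrano[2,3-f]chromen-3-yl)phenyl benzoate (isoflav-3-ene) | O=C(Oc1cc(O)ccc1C1=Cc2ccc3OC(=O)CCc3c2OC1)c1ccccc1
F5 | step 8 | 5-hydroxy-4-iodo-2-[(3R)-8-oxo-3,4,9,10-tetrahydro-2H,8H-pyrano[2,3-f]chromen-3-yl]phenyl benzoate | O=C(Oc1cc(O)c(I)cc1[C@@H]1COc2c(ccc3OC(=O)CCc23)C1)c1ccccc1
F6 | step 9 | 3-{(3R)-3-[2,4-dihydroxy-5-(2-methylbut-3-en-2-yl)phenyl]-7-hydroxy-3,4-dihydro-2H-chromen-8-yl}-N-methoxy-N-methylpropanamide | C=CC(C)(C)c1cc([C@@H]2COc3c(ccc(O)c3CCC(=O)N(C)OC)C2)c(O)cc1O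
F7 | step 4 | 5-hydroxy-2-oxochromane-6-carbaldehyde | O=Cc1ccc2OC(=O)CCc2c1O
A1 | alternative 1 | 3-(2,4-dihydroxyphenyl)-9,10-dihydro-4H,8H-pyrano[2,3-f]chromene-4,8-dione (isoflavone) | O=C1CCc2c(O1)ccc1C(=O)C(=COc21)c1ccc(O)cc1O
A2 | alternative 1 | (3R,4R)-3-(2,4-dihydroxyphenyl)-4-hydroxy-3,4,9,10-tetrahydro-2H,8H-pyrano[2,3-f]chromen-8-one (cis-isoflavan-4-ol) | Oc1ccc([C@@H]2COc3c(ccc4OC(=O)CCc34)[C@@H]2O)c(O)c1
A3 | alternative 2 | (2R)-2-[2,4-bis(benzyloxy)phenyl]-3-[4-(benzyloxy)-2-hydroxy-3-(3-hydroxy-3-methylbutyl)phenyl]propan-1-ol | c1ccccc1COc1ccc([C@@H](Cc2ccc(OCc3ccccc3)c(CCC(C)(C)O)c2O)CO)c(OCc2ccccc2)c1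
A4 | alternative 3 | (6aR,11aR)-cis-pterocarpan with free 9-OH and the 3-O/C4 δ-lactone (pterocarpan numbering) | Oc1ccc2c(c1)O[C@H]1c3ccc4OC(=O)CCc4c3OC[C@@H]21
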